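The cyclohexene ring of the bicyclic core (C4a, C5, C6, C7, C8, C8a of the tetrahydronaphthalene-1,4-dione) is not closed directly: it is made as a cyclobutane and enlarged by two carbons. In one flask, a visible-light [2+2] photocycloaddition joins a chromonyl methoxybenzoquinone to the terminal vinyl group of an (E)-labdatrienone, and the resulting 8-alkenylbicyclo[4.2.0]octenedione rearranges thermally (vinylcyclobutane to cyclohexene, 1,3-shift). The step exploits the allylic C5–C6=C7 unit next to quaternary C4a, whose α-keto, chromonyl-stabilised radical weakens the migrating bond, and it gives the C5 epimer (side chain cis to the chromone) that an endo Diels–Alder reaction would not. The diene comes from sclareolide, the quinone from a flavone.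

Key step: step 12

Remark: labdane numbering (C1–C20) is used for the terpenoid part and naphthalene-1,4-dione numbering (C4a quaternary, C8a–H) for the bicyclic core; TBS = tert-butyldimethylsilyl.

Step 1
Reactants: 1 (+)-sclareolide
Product: 2 methyl 13,14,15,16-tetranorlabd-8-en-12-oate
Conditions: conc. H2SO4, MeOH, reflux
Reagents that add atoms: methanol, CO
Why: Acid-catalysed methanolysis of the lactone with E1 loss of the tertiary C8 oxygen, then equilibration of the alkene isomers to the tetrasubstituted 8(9)-alkene under thermodynamic control; no new stereocentre.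

Step 2
Reactants: 2 methyl 13,14,15,16-tetranorlabd-8-en-12-oate
Product: 3 13,14,15,16-tetranorlabd-8-en-12-ol
Conditions: LiAlH4, THF, 0 °C
Reagents that add atoms: none
Why: Hydride reduction of the ester to the primary alcohol, to which the tetrasubstituted alkene is inert.

Step 3
Reactants: 3 13,14,15,16-tetranorlabd-8-en-12-ol
Product: 4 8α,9α-epoxy-13,14,15,16-tetranorlabdan-12-ol
Conditions: mCPBA, NaHCO3, CH2Cl2, 0 °C
Reagents that add atoms: 3-chloroperoxybenzoic acid (mCPBA), OOC(=O)c1cccc(Cl)c1
Why: Prilezhaev epoxidation of the electron-rich tetrasubstituted alkene from the α-face, opposite to the axial C10 methyl group, which sets the α C–O bond at C9.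

Step 4
Reactants: 4 8α,9α-epoxy-13,14,15,16-tetranorlabdan-12-ol
Product: 5 13,14,15,16-tetranorlabd-8(17)-ene-9α,12-diol
Conditions: Et2AlCl, lithium 2,2,6,6-tetramethylpiperidide (excess), benzene, 0 °C to rt
Reagents that add atoms: none
Why: Base-mediated isomerisation of the epoxide to the allylic alcohol: the bulky aluminium amide removes a syn proton from the unhindered C17 methyl group, the C8–O bond opens, and the oxygen stays on C9 with its α configuration beside the new exocyclic alkene.

Step 5
Reactants: 5 13,14,15,16-tetranorlabd-8(17)-ene-9α,12-diol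
Product: 6 13,14,15,16-tetranorlabd-8(17)-ene-7α,9α,12-triol
Conditions: SeO2 (cat.), t-BuOOH, CH2Cl2, rt
Reagents that add atoms: selenium dioxide, O=[Se]=O (oxygen donor, regenerated by tert-butyl hydroperoxide, CC(C)(C)OO)
Why: Riley allylic oxidation (ene reaction, then [2,3]-shift) at C7, the only allylic carbon of the 8(17)-alkene that bears hydrogen; the 7α-alcohol expected from axial delivery is oxidised away in the next step.

Step 6
Reactants: 6 13,14,15,16-tetranorlabd-8(17)-ene-7α,9α,12-triol
Product: 7 9α-hydroxy-7-oxo-13,14,15,16-tetranorlabd-8(17)-en-12-al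
Conditions: Dess–Martin periodinane (2.5 equiv), NaHCO3, CH2Cl2, 0 °C to rt; crude product used directly
Reagents that add atoms: none
Why: Dess–Martin oxidation turns the primary alcohol into the aldehyde and the allylic secondary alcohol into the enone in one operation, while the tertiary 9-OH cannot be oxidised.

Step 7
Reactants: 7 9α-hydroxy-7-oxo-13,14,15,16-tetranorlabd-8(17)-en-12-al
Product: 8 (12E)-9α-hydroxy-7-oxo-15-norlabda-8(17),12-dien-14-al
Conditions: Ph3P=C(Me)CHO, benzene, 70 °C
Reagents that add atoms: 2-(triphenylphosphoranylidene)propanal, CC(C=O)=P(c1ccccc1)(c1ccccc1)c1ccccc1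
Why: Wittig olefination with a stabilised ylide, which reacts only with the aldehyde and gives the (E)-trisubstituted enal.

Step 8
Reactants: 8 (12E)-9α-hydroxy-7-oxo-15-norlabda-8(17),12-dien-14-al
Product: 9 (12E)-9α-hydroxylabda-8(17),12,14-trien-7-one
Conditions: Ph3PCH3Br, KN(SiMe3)2, THF, −78 to −20 °C
Reagents that add atoms: methyltriphenylphosphonium bromide, C[P+](c1ccccc1)(c1ccccc1)c1ccccc1.[Br-]
Why: Wittig methylenation of the aldehyde, which at low temperature is far more electrophilic than the hindered C7 ketone, completes the (E)-diene without touching the C12=C13 geometry.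

Step 9
Reactants: 10 2',4',6'-trihydroxyacetophenone; 11 2,4,5-trimethoxybenzoyl chloride
Product: 13 5,7-dihydroxy-2-(2,4,5-trimethoxyphenyl)-4H-chromen-4-one, via 1,3-diketone 12 (not isolated)
Conditions: LiN(SiMe3)2 (4 equiv), THF, −78 °C to rt; aq. HCl; then AcOH, H2SO4 (cat.), 95 °C
Reagents that add atoms: none
Why: C-acylation of the polylithiated acetophenone enolate (Baker–Venkataraman-type 1,3-diketone synthesis), followed by acid-catalysed cyclodehydration to the flavone.

Step 10
Reactants: 13 5,7-dihydroxy-2-(2,4,5-trimethoxyphenyl)-4H-chromen-4-one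
Product: 14 5,7-bis(tert-butyldimethylsilyloxy)-2-(2,4,5-trimethoxyphenyl)-4H-chromen-4-one
Conditions: TBSOTf, 2,6-lutidine, CH2Cl2, 0 °C to rt
Reagents that add atoms: tert-butyldimethylsilyl trifluoromethanesulfonate, CC(C)(C)[Si](C)(C)OS(=O)(=O)C(F)(F)F
Why: Silylation of both phenols (the chelated 5-OH needs the silyl triflate) masks the O–H bonds that would otherwise reduce the quinone triplet in step 12.

Step 11
Reactants: 14 5,7-bis(tert-butyldimethylsilyloxy)-2-(2,4,5-trimethoxyphenyl)-4H-chromen-4-one
Product: 15 2-[5,7-bis(tert-butyldimethylsilyloxy)-4-oxo-4H-chromen-2-yl]-5-methoxy-1,4-benzoquinone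
Conditions: (NH4)2Ce(NO3)6, MeCN/H2O, 0 °C
Reagents that add atoms: water, O
Why: Oxidative demethylation of the para-dimethoxy pair gives the 1,4-benzoquinone, and the third methoxy group survives as the vinylogous ester.

Step 12
Reactants: 9 (12E)-9α-hydroxylabda-8(17),12,14-trien-7-one (slight excess); 15 2-[5,7-bis(tert-butyldimethylsilyloxy)-4-oxo-4H-chromen-2-yl]-5-methoxy-1,4-benzoquinone
Product: 17 5,7-bis-O-TBS ether of the target with the (4aS,5R,8aR) core, via vinylcyclobutane 16 (not isolated)
Conditions: 450 nm LEDs, degassed PhCF3, −20 °C, to full conversion of 15; then dark, 95 °C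
Reagents that add atoms: none
Why: Blue light excites only quinone 15; its triplet bonds through the unsubstituted ring carbon (later C8a) to the terminal CH2 of the s-trans diene of 9, giving the best-stabilised 1,4-diradical (a tertiary α-keto radical conjugated with the chromone, plus an allyl radical), which after spin inversion closes by radical recombination at the near allyl carbon to the cis-fused cyclobutane 16, a quinone–alkene [2+2] photocycloaddition in which the transoid allyl radical cannot yet reach a six-membered ring. On warming, the strained C1–C8 bond of 16 (quaternary chromonyl carbon to allylic carbon) should homolyse to the same kind of singlet diradical, now from the cisoid rotamer, and this recombines at the far allyl terminus, a vinylcyclobutane-to-cyclohexene rearrangement (formal 1,3-sigmatropic shift) that takes two alkene carbons into the ring, moves the double bond to C6=C7 and forms the C4a–C5 bond. C8a–H is set in the photocycloaddition and is not touched afterwards; C4a must re-bond with retention because only the cis-fused six-membered ring can close; C5 follows from the E geometry of the migrating terminus together with a suprafacial, least-motion shift from a cyclobutane whose butenyl arm is trans to the chromonyl group, which places the labdanylmethyl group cis to the chromone, the relationship an endo Diels–Alder reaction would not give. The step needs regioselectivity (secured by diradical stability and the unhindered CH2 terminus), chemoselectivity for the electron-rich diene over the hindered enone of 9 and for the chromonyl-substituted C=C of 15, and the butenyl arm trans to the chromonyl group in 16 (expected from the bulk of the angular substituent). The two faces of the quinone differ only through the remote labdane unit, so no facial bias is expected: the diastereomer with the mirror-image bicyclic core should form beside 17 and has to be removed by chromatography here.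

Step 13
Reactants: 17 5,7-bis-O-TBS ether of the target
Product: 18 CNP0241859.1, (4aS,5R,8aR)-4a-(5,7-dihydroxy-4-oxo-4H-chromen-2-yl)-5-{[(1S,4aS,8aS)-1-hydroxy-5,5,8a-trimethyl-2-methylidene-3-oxodecahydronaphthalen-1-yl]methyl}-2-methoxy-6-methyl-4a,5,8,8a-tetrahydronaphthalene-1,4-dione
Conditions: HF·pyridine, pyridine, THF, 0 °C
Reagents that add atoms: none
Why: Fluoride cleaves the two aryl silyl ethers under buffered, non-basic conditions, so the cis ring fusion (C8a–H is α to a ketone), the α-methylene ketone and the tertiary allylic alcohol are not affected.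

Compound list
1 | (+)-sclareolide | C[C@@]12CC[C@H]3C(C)(C)CCC[C@]3(C)[C@H]1CC(=O)O2 | starting material
2 | methyl 13,14,15,16-tetranorlabd-8-en-12-oate | COC(=O)CC1=C(C)CC[C@H]2C(C)(C)CCC[C@]12C | intermediate
3 | 13,14,15,16-tetranorlabd-8-en-12-ol | OCCC1=C(C)CC[C@H]2C(C)(C)CCC[C@]12C | intermediate
4 | 8α,9α-epoxy-13,14,15,16-tetranorlabdan-12-ol | C[C@@]12CC[C@H]3C(C)(C)CCC[C@]3(C)[C@]1(CCO)O2 | intermediate
5 | 13,14,15,16-tetranorlabd-8(17)-ene-9α,12-diol | C=C1CC[C@H]2C(C)(C)CCC[C@]2(C)[C@@]1(O)CCO | intermediate
6 | 13,14,15,16-tetranorlabd-8(17)-ene-7α,9α,12-triol | C=C1[C@H](O)C[C@H]2C(C)(C)CCC[C@]2(C)[C@@]1(O)CCO | intermediate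
7 | 9α-hydroxy-7-oxo-13,14,15,16-tetranorlabd-8(17)-en-12-al | C=C1C(=O)C[C@H]2C(C)(C)CCC[C@]2(C)[C@@]1(O)CC=O | intermediate
8 | (12E)-9α-hydroxy-7-oxo-15-norlabda-8(17),12-dien-14-al | C=C1C(=O)C[C@H]2C(C)(C)CCC[C@]2(C)[C@@]1(O)C/C=C(\C)C=O | intermediate
9 | (12E)-9α-hydroxylabda-8(17),12,14-trien-7-one | C=C1C(=O)C[C@H]2C(C)(C)CCC[C@]2(C)[C@@]1(O)C/C=C(C)/C=C | intermediate
10 | 2',4',6'-trihydroxyacetophenone | CC(=O)c1c(O)cc(O)cc1O | starting material
11 | 2,4,5-trimethoxybenzoyl chloride | COc1cc(OC)c(C(=O)Cl)cc1OC | starting material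
12 | 1-(2,4,6-trihydroxyphenyl)-3-(2,4,5-trimethoxyphenyl)propane-1,3-dione | O=C(CC(=O)c1cc(OC)c(OC)cc1OC)c1c(O)cc(O)cc1O | intermediate
13 | 5,7-dihydroxy-2-(2,4,5-trimethoxyphenyl)-4H-chromen-4-one | O=c1cc(-c2cc(OC)c(OC)cc2OC)oc2cc(O)cc(O)c12 | intermediate
14 | 5,7-bis(tert-butyldimethylsilyloxy)-2-(2,4,5-trimethoxyphenyl)-4H-chromen-4-one | O=c1cc(-c2cc(OC)c(OC)cc2OC)oc2cc(O[Si](C)(C)C(C)(C)C)cc(O[Si](C)(C)C(C)(C)C)c12 | intermediate
15 | 2-[5,7-bis(tert-butyldimethylsilyloxy)-4-oxo-4H-chromen-2-yl]-5-methoxy-1,4-benzoquinone | COC1=CC(=O)C(=CC1=O)c1cc(=O)c2c(O[Si](C)(C)C(C)(C)C)cc(O[Si](C)(C)C(C)(C)C)cc2o1 | intermediate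
16 | (1S,6R,8R)-1-[5,7-bis(tert-butyldimethylsilyloxy)-4-oxo-4H-chromen-2-yl]-4-methoxy-8-[(2E)-4-(9α-hydroxy-7-oxo-labdane decalin unit, attached through C11)but-2-en-2-yl]bicyclo[4.2.0]oct-3-ene-2,5-dione; cis-fused, butenyl arm trans to the chromonyl group | C=C1C(=O)C[C@H]2C(C)(C)CCC[C@]2(C)[C@@]1(O)C/C=C(C)/[C@H]1C[C@H]2C(=O)C(OC)=CC(=O)[C@@]12c1cc(=O)c2c(O[Si](C)(C)C(C)(C)C)cc(O[Si](C)(C)C(C)(C)C)cc2o1 | intermediate
17 | 5,7-bis-O-TBS ether of the target, (4aS,5R,8aR) core | C=C1C(=O)C[C@H]2C(C)(C)CCC[C@]2(C)[C@@]1(O)C[C@@H]1C(C)=CC[C@H]2C(=O)C(OC)=CC(=O)[C@@]12c1cc(=O)c2c(O[Si](C)(C)C(C)(C)C)cc(O[Si](C)(C)C(C)(C)C)cc2o1 | intermediate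
18 | CNP0241859.1 | C=C1C(=O)C[C@H]2C(C)(C)CCC[C@]2(C)[C@@]1(O)C[C@@H]1C(C)=CC[C@H]2C(=O)C(OC)=CC(=O)[C@@]12c1cc(=O)c2c(O)cc(O)cc2o1 | target

Total step count: 13. Longest linear sequence: 10 steps (steps 1–8, 12 and 13).

Steps most likely to fail

1. Step 12. The quinone face is not discriminated by the remote labdane unit. The quinone triplet may also add through its carbonyl group (Paternò–Büchi) or abstract allylic hydrogen. The diradical may lose its stereochemical memory by antarafacial recombination, or the cyclobutane may revert and the fragments then combine in an ordinary Diels–Alder reaction; either would give the C5 epimer. Fallback: setting out from 15, acid-catalysed exchange of the vinylogous-ester methoxy group for the 8-phenylmenthol enantiomer that delivers the core configuration of 17 (camphorsulfonic acid, molecular sieves, toluene) gives the 8-phenylmenthyloxy quinone F1. Its phenyl ring should stack over one face of the quinone, so that irradiation with 9 and warming as in step 12 gives, through the auxiliary-bearing cyclobutane F2, the ring-expanded auxiliary ether F3 with one sense of the core; which enantiomer of the auxiliary gives the required sense is to be established on the first run. Exchange of the auxiliary for methanol (MeOH, pyridinium p-toluenesulfonate) comes back to 17.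

2. Step 4. The amide base may abstract a proton at C11 or C7 instead of C17, or the C12 alkoxide may attack the activated epoxide to give a tetrahydrofuran. Fallback: setting out from 3, a Schenck ene reaction with singlet oxygen (O2, tetraphenylporphyrin, visible light, CH2Cl2, −20 °C) from the α-face should give the 9α-hydroperoxide F4 with the exocyclic alkene, and reduction with PPh3 comes back to 5.

3. Step 8. The non-stabilised ylide may add to the α-methylene ketone, and the β-hydroxy carbonyl array may undergo retro-aldol cleavage or dehydration under basic conditions. Fallback: setting out from 6, selective oxidation of the primary alcohol (TEMPO, PhI(OAc)2, CH2Cl2) gives the dihydroxy aldehyde F5. The two Wittig reactions of steps 7 and 8 then run on a substrate without an enone and give the dihydroxy enal F6 and the trienediol F7. Allylic oxidation of the 7-OH with MnO2 comes back to 9.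

Further compounds
F1 | step 12 | 2-[5,7-bis(tert-butyldimethylsilyloxy)-4-oxo-4H-chromen-2-yl]-5-(8-phenylmenthyloxy)-1,4-benzoquinone (one enantiomer; auxiliary stereocentres left unspecified in the SMILES of F1–F3) | CC1CCC(C(C1)OC1=CC(=O)C(=CC1=O)c1cc(=O)c2c(O[Si](C)(C)C(C)(C)C)cc(O[Si](C)(C)C(C)(C)C)cc2o1)C(C)(C)c1ccccc1
F2 | step 12 | analogue of cyclobutane 16 with 8-phenylmenthyloxy in place of methoxy | C=C1C(=O)C[C@H]2C(C)(C)CCC[C@]2(C)[C@@]1(O)C/C=C(C)/[C@H]1C[C@H]2C(=O)C(OC3CC(C)CCC3C(C)(C)c3ccccc3)=CC(=O)[C@@]12c1cc(=O)c2c(O[Si](C)(C)C(C)(C)C)cc(O[Si](C)(C)C(C)(C)C)cc2o1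
F3 | step 12 | analogue of 17 with 8-phenylmenthyloxy in place of methoxy | C=C1C(=O)C[C@H]2C(C)(C)CCC[C@]2(C)[C@@]1(O)C[C@@H]1C(C)=CC[C@H]2C(=O)C(OC3CC(C)CCC3C(C)(C)c3ccccc3)=CC(=O)[C@@]12c1cc(=O)c2c(O[Si](C)(C)C(C)(C)C)cc(O[Si](C)(C)C(C)(C)C)cc2o1
F4 | step 4 | 9α-hydroperoxy-13,14,15,16-tetranorlabd-8(17)-en-12-ol | C=C1CC[C@H]2C(C)(C)CCC[C@]2(C)[C@@]1(OO)CCO
F5 | step 8 | 7α,9α-dihydroxy-13,14,15,16-tetranorlabd-8(17)-en-12-al | C=C1[C@H](O)C[C@H]2C(C)(C)CCC[C@]2(C)[C@@]1(O)CC=O
F6 | step 8 | (12E)-7α,9α-dihydroxy-15-norlabda-8(17),12-dien-14-al | C=C1[C@H](O)C[C@H]2C(C)(C)CCC[C@]2(C)[C@@]1(O)C/C=C(\C)C=O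
F7 | step 8 | (12E)-labda-8(17),12,14-triene-7α,9α-diol | C=C1[C@H](O)C[C@H]2C(C)(C)CCC[C@]2(C)[C@@]1(O)C/C=C(C)/C=C
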